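**Plan**
- Cuts, in retrosynthetic order: the O7 senecioate and O9 tiglate; the ring bond C9–C10; the C5 side chain back to a C5 ketone; the cyclobutane bonds C5–C11 and C4–C10. This leaves an open-chain dienoic acid joined by a C1–C2 aldol.
- Enabling feature: C10 is the methyl-bearing quaternary one-carbon bridge of the bicyclo[3.1.1]heptenone (cyclobutane C4–C5–C11–C10). It is bonded to the oxygenated C9, and C9 is β to the C7 carbonyl through C8 inside the seven-membered ring C5–C6–C7–C8–C9–C10–C11. A tertiary C10 radical and a β-alkoxy vinyl ketone can therefore make C9–C10.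
- Forward order: vinylogous aldol joins the chain; an intramolecular ketene [2+2] forms the cyclobutane and six-membered ring together; the side chain is grown on C5; the ring enone is unveiled; the seven-membered ring is closed by decarboxylative radical addition; the esters come last.
- Stereochemistry: C1 (catalytic asymmetric aldol) sets C4/C11 in the [2+2] and directs hydrogen to C5, then becomes the ketone. C10 follows from the tether, C9 from the E enol ether carrying a chiral benzylic group, and C7 from 1,3-anti hydride delivery out of O9.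

Key step: step 21

Numbering: ring atoms keep the numbers of the target (C1 ketone, C2=C3, bridgeheads C4 and C11, one-carbon bridges C5 and C10, chain C6–C9).
Assumption: the sense of induction of the bisphosphoramide catalyst in step 5 is taken from its behaviour with other enals; the configuration of 8 is to be checked (MTPA esters) and the antipodal catalyst used if needed.
Remark: a plain 4-methoxybenzyl ether at O9 would not bias C9, because the bicycle is locally mirror-symmetric beneath the cyclobutane; O9 therefore carries the (R)-1-(4-methoxyphenyl)ethyl group, which is cleaved like a PMB ether.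
Remark: the alkene geometry of 15/16 and the centres C6 of 17 and C7 of 22 are mixtures that are erased later; C3 of 17–20 is erased in step 14.

**Step 1**
Reactants: 1 1-[(tert-butyldimethylsilyl)oxy]propan-2-one; 2 ethyl (triphenylphosphoranylidene)acetate
Product: 3 ethyl (2E)-4-[(tert-butyldimethylsilyl)oxy]-3-methylbut-2-enoate
Conditions: toluene, 100 °C
Reagents that add atoms: none
Why: Wittig olefination of an α-silyloxy ketone with a stabilised ylide should be E-selective, placing the methyl group cis to the ester carbon.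

**Step 2**
Reactants: 3 the E enoate
Product: 4 (2E)-4-[(tert-butyldimethylsilyl)oxy]-3-methylbut-2-en-1-ol
Conditions: i-Bu2AlH (2.2 equiv), CH2Cl2, −78 °C; aq. potassium sodium tartrate
Reagents that add atoms: none
Why: 1,2-reduction of the unsaturated ester by the aluminium hydride should give the allylic alcohol without touching alkene geometry or the silyl ether.

**Step 3**
Reactants: 4 the allylic alcohol
Product: 5 (2E)-4-[(tert-butyldimethylsilyl)oxy]-3-methylbut-2-enal
Conditions: MnO2, CH2Cl2, rt
Reagents that add atoms: none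
Why: allylic oxidation with activated MnO2 stops at the enal and keeps the E geometry.

**Step 4**
Reactants: 6 ethyl 3-methylbut-2-enoate
Product: 7 tert-butyl[(1-ethoxy-3-methylbuta-1,3-dien-1-yl)oxy]dimethylsilane
Conditions: LiN(i-Pr)2, THF/DMPU, −78 °C; then TBSCl
Reagents that add atoms: tert-butylchlorodimethylsilane, CC(C)(C)[Si](C)(C)Cl
Why: γ-deprotonation and O-silylation of the extended enolate is the standard preparation of a silyl dienol ether for vinylogous Mukaiyama chemistry.

**Step 5**
Reactants: 5 the enal; 7 the silyl dienol ether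
Product: 8 ethyl (2E,5S,6E)-8-[(tert-butyldimethylsilyl)oxy]-5-hydroxy-3,7-dimethylocta-2,6-dienoate
Conditions: SiCl4 (1.1 equiv), (S,S)-binaphthyldiamine-derived bisphosphoramide (5 mol %), i-Pr2NEt (10 mol %), CH2Cl2, −72 °C; aq. NaHCO3
Reagents that add atoms: none
Why: in this Lewis-base-activated SiCl4 vinylogous Mukaiyama aldol the dienolate should react at its γ-carbon on the Si face of the enal exposed by the chiral phosphoramide-bound silicon cation, setting the carbinol (later C1) as S.

**Step 6**
Reactants: 8 the δ-hydroxy enoate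
Product: 9 ethyl (2E,5S,6E)-8-[(tert-butyldimethylsilyl)oxy]-3,7-dimethyl-5-[(triethylsilyl)oxy]octa-2,6-dienoate
Conditions: Et3SiCl, imidazole, CH2Cl2, 0 °C
Reagents that add atoms: chlorotriethylsilane, CC[Si](Cl)(CC)CC
Why: silylation of the secondary alcohol; the triethylsilyl group is chosen because it can later be removed beside the neopentyl TBS ether.

**Step 7**
Reactants: 9 the bis-silyl ester
Product: 10 (2E,5S,6E)-8-[(tert-butyldimethylsilyl)oxy]-3,7-dimethyl-5-[(triethylsilyl)oxy]octa-2,6-dienoic acid
Conditions: LiOH, THF/MeOH/H2O, rt; cold dilute HCl to pH 4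
Reagents that add atoms: lithium hydroxide, [Li+].[OH-]
Why: saponification of the ethyl ester, which both silyl ethers should survive.

**Step 8**
Reactants: 10 the dienoic acid
Product: 13 7-{[(tert-butyldimethylsilyl)oxy]methyl}-7-methyl-2-methylidene-4-[(triethylsilyl)oxy]bicyclo[3.1.1]heptan-6-one (C5 ketone; C3 exocyclic methylene; 1S-OTES on the side of the C5 bridge; C10 methyl syn and CH2OTBS anti to the C1–C3 bridge), via acid chloride 11 (not isolated), via vinylketene 12 (not isolated)
Conditions: NaH (1.0 equiv), then (COCl)2, DMF (cat.), toluene, 0 °C; added over 6 h to Et3N (5 equiv), toluene, 110 °C (0.01 M)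
Reagents that add atoms: none
Why: thermal intramolecular ketene–alkene [2+2] cycloaddition of the vinylketene, in which the ketene carbonyl carbon bonds to the less substituted alkene carbon (C11) and the ketene α-carbon to the tertiary one (C10) to give the bridged bicycle over a three-atom tether; alkene geometry is retained (methyl syn to the C1–C3 bridge) and A(1,3) strain turns the C1 silyloxy group away from the C10 substituents, so C1 fixes C11 and C4.

**Step 9**
Reactants: 13 the bicyclic ketone; 14 triethyl 2-phosphonopropionate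
Product: 15 ethyl 2-(bicycloheptan-6-ylidene)propanoate, i.e. 13 with C5=C6(CH3)CO2Et in place of C5=O (both alkene isomers)
Conditions: NaH, DME, 0 → 85 °C
Reagents that add atoms: none
Why: Horner–Wadsworth–Emmons olefination, which strained cyclobutanones undergo even with α-branched phosphonates, and the bridgehead α-carbons cannot enolise.

**Step 10**
Reactants: 15 the alkylidene ester
Product: 16 the C1 alcohol of 15
Conditions: HF·pyridine, pyridine, THF, 0 °C
Reagents that add atoms: none
Why: buffered fluoride should cleave the secondary triethylsilyl ether much faster than the neopentyl TBS ether without protonating the exocyclic alkenes.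

**Step 11**
Reactants: 16 the hydroxy alkylidene ester
Product: 17 ethyl 2-(bicycloheptan-6-yl)propanoate with C5–H syn to the C1–C3 bridge (side chain anti), C3 methyl on the side of the C10 bridge, free C1 hydroxyl (C6 epimers)
Conditions: H2 (10 bar), [Ir(cod)(PCy3)(py)]PF6 (10 mol %), CH2Cl2, rt
Reagents that add atoms: none
Why: hydroxyl-directed hydrogenation, in which the C1 hydroxyl lying over the C5 bridge binds the cationic iridium centre and delivers hydrogen to C5 on the face syn to the C1–C3 bridge, pushing the side chain anti; the exocyclic methylene is reduced as well.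

**Step 12**
Reactants: 17 the hydroxy ester
Product: 18 ethyl 2-methyl-2-(bicycloheptan-6-yl)propanoate (C6 gem-dimethyl, otherwise as 17)
Conditions: LiN(i-Pr)2 (2.5 equiv), THF, −78 → −20 °C; MeI (1.3 equiv), DMPU
Reagents that add atoms: iodomethane, CI
Why: ester enolate alkylation of the alkoxide–enolate dianion creates the quaternary C6, the lithium alkoxide being inert to iodomethane at this temperature.

**Step 13**
Reactants: 18 the gem-dimethyl ester
Product: 19 the diol (C7 primary alcohol, C1 secondary alcohol)
Conditions: LiAlH4, THF, 0 °C → rt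
Reagents that add atoms: none
Why: hydride reduction of the hindered ester to the neopentyl alcohol.

**Step 14**
Reactants: 19 the diol
Product: 21 enone aldehyde (C1 ketone; C2=C3 with C3 methyl; C7 aldehyde on C6 gem-dimethyl; C10 methyl and CH2OTBS), via keto aldehyde 20 (not isolated)
Conditions: IBX (5 equiv), DMSO, 80 °C
Reagents that add atoms: none
Why: 2-iodoxybenzoic acid oxidises both alcohols and then dehydrogenates the C1 ketone, which can enolise only toward C2 because C11 is a bridgehead, while the aldehyde has no α-hydrogen.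

**Step 15**
Reactants: 21 the enone aldehyde
Product: 22 the propargylic alcohol (C7 epimers)
Conditions: HC≡CMgBr (1.2 equiv), THF, −78 °C
Reagents that add atoms: ethynylmagnesium bromide, C#C[Mg]Br
Why: Grignard addition, in which the aldehyde should react faster than the conjugated, hindered C1 ketone at low temperature.

**Step 16**
Reactants: 22 the propargylic alcohol
Product: 23 the ynone (C7 ketone bearing C8≡C9–H)
Conditions: 1,1,1-triacetoxy-1,1-dihydro-1,2-benziodoxol-3(1H)-one (DMP), NaHCO3, CH2Cl2, 0 °C
Reagents that add atoms: none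
Why: buffered periodinane oxidation of a propargylic alcohol to the ynone without acid or base.

**Step 17**
Reactants: 23 the ynone; 24 (1R)-1-(4-methoxyphenyl)ethan-1-ol
Product: 25 the (E)-β-[(1R)-1-(4-methoxyphenyl)ethoxy]vinyl ketone (C10 CH2OTBS)
Conditions: PMe3 (10 mol %), CH2Cl2, 0 °C → rt
Reagents that add atoms: none
Why: phosphine-catalysed oxa-Michael addition of an alcohol to a terminal ynone gives the E β-alkoxy vinyl ketone, and the β,β-disubstituted ring enone should not compete.

**Step 18**
Reactants: 25 the silyl ether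
Product: 26 the C10 hydroxymethyl compound
Conditions: Bu4NF, AcOH (1:1), THF, 40 °C
Reagents that add atoms: none
Why: acetic-acid-buffered fluoride removes the TBS group under conditions the vinylogous ester and the benzylic ether should tolerate.

**Step 19**
Reactants: 26 the primary alcohol
Product: 28 the C10 carboxylic acid, via aldehyde 27 (not isolated)
Conditions: TEMPO (20 mol %), PhI(OAc)2, CH2Cl2, rt; then NaClO2, NaH2PO4, 2-methylbut-2-ene, t-BuOH/H2O, 0 °C
Reagents that add atoms: sodium chlorite, [Na+].[O-]Cl=O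
Why: oxoammonium oxidation to the aldehyde followed by Pinnick oxidation, with the alkene scavenger protecting the enol ether and the anisyl ring from hypochlorite.

**Step 20**
Reactants: 28 the acid; 29 N-hydroxyphthalimide
Product: 30 the N-phthalimidoyl ester (C10 carboxyl anti, methyl syn to the C1–C3 bridge)
Conditions: N,N'-diisopropylcarbodiimide, DMAP (10 mol %), CH2Cl2, rt
Reagents that add atoms: none
Why: carbodiimide esterification, routine for tertiary acids, gives the redox-active ester.

**Step 21**
Reactants: 30 the N-phthalimidoyl ester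
Product: 31 (9R)-9-[(1R)-1-(4-methoxyphenyl)ethoxy]longipin-2-ene-1,7-dione
Conditions: Ru(bpy)3(PF6)2 (2 mol %), diethyl 2,6-dimethyl-1,4-dihydropyridine-3,5-dicarboxylate (Hantzsch ester, 1.5 equiv), CH2Cl2 (0.005 M), blue LEDs, rt
Reagents that add atoms: none
Why: The light-excited divalent ruthenium complex is quenched by the Hantzsch ester, and the monovalent ruthenium complex so formed reduces the phthalimide ester, which loses phthalimide anion and CO2 to give the tertiary C10 cyclobutyl radical; this adds to C9, and the α-keto radical at C8 is reduced and protonated by the oxidised Hantzsch ester. The closest known reactions are reductive decarboxylative Giese additions of tertiary radicals from N-(acyloxy)phthalimides and radical cyclisations onto β-alkoxy acrylates and enones. The seven-membered ring closes 7-endo-trig, preferred to 6-exo attack at C8 because the nucleophilic radical seeks the β-carbon of the enone and because the rotamer that would bring C8 beneath C10 puts C7 into the most crowded position under the cyclobutane. C10 is controlled by the tether: the chain hangs from C5 on the face anti to the C1–C3 bridge, so C9 can bond only there and the methyl group ends syn to that bridge, whatever the configuration of the ester was. C9 is controlled by the enol ether: the E geometry holds the alkoxy group pseudo-equatorial, and the tie between the two near-mirror transition states (chain swung beneath C11 or beneath C4) is broken by the (R)-arylethyl group, whose aryl ring, in the s-trans conformation with the carbinol hydrogen in the enone plane, must lie on the enone face turned away from the core, the arrangement that leads to 9R. The step needs cyclisation to outrun hydrogen transfer to the C10 radical and the product to keep its β-alkoxy group, which high dilution and the absence of amine base are meant to secure.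

**Step 22**
Reactants: 31 the tricyclic ether
Product: 32 (9R)-9-hydroxylongipin-2-ene-1,7-dione
Conditions: DDQ, CH2Cl2/pH 7 buffer (10:1), 0 °C
Reagents that add atoms: none
Why: oxidative cleavage of the electron-rich benzylic ether, as for a PMB ether, frees O9 without base and so without β-elimination or retro-aldol opening.

**Step 23**
Reactants: 32 the β-hydroxy ketone; 33 (2E)-2-methylbut-2-enal
Product: 34 (7R,9R)-7-hydroxy-9-[(2E)-2-methylbut-2-enoyloxy]longipin-2-en-1-one
Conditions: SmI2 (30 mol %, premixed with 33, 8 equiv), THF, −10 °C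
Reagents that add atoms: none
Why: Evans–Tishchenko reaction, in which the hemiacetal formed on O9 and held by trivalent samarium passes its hydride to the C7 carbonyl through a six-membered chair, giving the 1,3-anti (trans) C7 alcohol and leaving the aldehyde carbon as the O9 tiglate.

**Step 24**
Reactants: 34 the hydroxy tiglate; 35 3-methylbut-2-enoyl chloride
Product: 36 (7R,9R)-7-(3-methylbut-2-enoyloxy)-9-[(2E)-2-methylbut-2-enoyloxy]longipin-2-en-1-one (CNP0277258.1)
Conditions: pyridine, DMAP (cat.), CH2Cl2, 0 °C → rt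
Reagents that add atoms: none
Why: acylation of the remaining secondary alcohol, with pyridine rather than a trialkylamine to avoid deconjugation through the vinylketene; the trans 1,3-relationship should prevent acyl migration.

**Compound list**
1 | 1-[(tert-butyldimethylsilyl)oxy]propan-2-one | CC(=O)CO[Si](C)(C)C(C)(C)C | starting material
2 | ethyl (triphenylphosphoranylidene)acetate | CCOC(=O)C=P(c1ccccc1)(c1ccccc1)c1ccccc1 | starting material
3 | ethyl (2E)-4-[(tert-butyldimethylsilyl)oxy]-3-methylbut-2-enoate | CCOC(=O)/C=C(\C)CO[Si](C)(C)C(C)(C)C | intermediate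
4 | (2E)-4-[(tert-butyldimethylsilyl)oxy]-3-methylbut-2-en-1-ol | OC/C=C(\C)CO[Si](C)(C)C(C)(C)C | intermediate
5 | (2E)-4-[(tert-butyldimethylsilyl)oxy]-3-methylbut-2-enal | O=C/C=C(\C)CO[Si](C)(C)C(C)(C)C | intermediate
6 | ethyl 3-methylbut-2-enoate | CCOC(=O)C=C(C)C | starting material
7 | tert-butyl[(1-ethoxy-3-methylbuta-1,3-dien-1-yl)oxy]dimethylsilane | C=C(C)C=C(OCC)O[Si](C)(C)C(C)(C)C | intermediate
8 | ethyl (2E,5S,6E)-8-[(tert-butyldimethylsilyl)oxy]-5-hydroxy-3,7-dimethylocta-2,6-dienoate | CCOC(=O)/C=C(\C)C[C@H](O)/C=C(\C)CO[Si](C)(C)C(C)(C)C | intermediate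
9 | ethyl (2E,5S,6E)-8-[(tert-butyldimethylsilyl)oxy]-3,7-dimethyl-5-[(triethylsilyl)oxy]octa-2,6-dienoate | CCOC(=O)/C=C(\C)C[C@H](O[Si](CC)(CC)CC)/C=C(\C)CO[Si](C)(C)C(C)(C)C | intermediate
10 | (2E,5S,6E)-8-[(tert-butyldimethylsilyl)oxy]-3,7-dimethyl-5-[(triethylsilyl)oxy]octa-2,6-dienoic acid | OC(=O)/C=C(\C)C[C@H](O[Si](CC)(CC)CC)/C=C(\C)CO[Si](C)(C)C(C)(C)C | intermediate
11 | acid chloride of 10 (not isolated) | ClC(=O)/C=C(\C)C[C@H](O[Si](CC)(CC)CC)/C=C(\C)CO[Si](C)(C)C(C)(C)C | intermediate
12 | (5S,6E)-8-[(tert-butyldimethylsilyl)oxy]-7-methyl-3-methylidene-5-[(triethylsilyl)oxy]octa-1,6-dien-1-one, the vinylketene (not isolated) | O=C=CC(=C)C[C@H](O[Si](CC)(CC)CC)/C=C(\C)CO[Si](C)(C)C(C)(C)C | intermediate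
13 | 7-{[(tert-butyldimethylsilyl)oxy]methyl}-7-methyl-2-methylidene-4-[(triethylsilyl)oxy]bicyclo[3.1.1]heptan-6-one (C5 ketone, C3=CH2, 1S-OTES on the side of the C5 bridge, C10 methyl syn and CH2OTBS anti to the C1–C3 bridge) | O=C1[C@@H]2C(=C)C[C@H](O[Si](CC)(CC)CC)[C@H]1[C@]2(C)CO[Si](C)(C)C(C)(C)C | intermediate
14 | triethyl 2-phosphonopropionate | CCOC(=O)C(C)P(=O)(OCC)OCC | starting material
15 | ethyl 2-(bicycloheptan-6-ylidene)propanoate: 13 with C5=C6(CH3)CO2Et (alkene isomers) | CCOC(=O)C(C)=C1[C@@H]2C(=C)C[C@H](O[Si](CC)(CC)CC)[C@H]1[C@]2(C)CO[Si](C)(C)C(C)(C)C | intermediate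
16 | C1 alcohol of 15 | CCOC(=O)C(C)=C1[C@@H]2C(=C)C[C@H](O)[C@H]1[C@]2(C)CO[Si](C)(C)C(C)(C)C | intermediate
17 | ethyl 2-(bicycloheptan-6-yl)propanoate: C5–H syn to the C1–C3 bridge, C3 methyl on the side of the C10 bridge, C1 hydroxyl, C6 epimers | CCOC(=O)C(C)[C@H]1[C@@H]2[C@@H](C)C[C@H](O)[C@H]1[C@]2(C)CO[Si](C)(C)C(C)(C)C | intermediate
18 | ethyl 2-methyl-2-(bicycloheptan-6-yl)propanoate: 17 with C6 gem-dimethyl | CCOC(=O)C(C)(C)[C@H]1[C@@H]2[C@@H](C)C[C@H](O)[C@H]1[C@]2(C)CO[Si](C)(C)C(C)(C)C | intermediate
19 | diol: C7 primary alcohol and C1 secondary alcohol | OCC(C)(C)[C@H]1[C@@H]2[C@@H](C)C[C@H](O)[C@H]1[C@]2(C)CO[Si](C)(C)C(C)(C)C | intermediate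
20 | keto aldehyde: C1 ketone, C7 aldehyde, C2–C3 saturated (not isolated) | O=CC(C)(C)[C@H]1[C@@H]2[C@@H](C)CC(=O)[C@H]1[C@]2(C)CO[Si](C)(C)C(C)(C)C | intermediate
21 | enone aldehyde: C1 ketone, C2=C3(CH3), C7 aldehyde, C10 methyl and CH2OTBS | O=CC(C)(C)[C@H]1[C@@H]2C(C)=CC(=O)[C@H]1[C@]2(C)CO[Si](C)(C)C(C)(C)C | intermediate
22 | propargylic alcohol at C7 (epimers) | C#CC(O)C(C)(C)[C@H]1[C@@H]2C(C)=CC(=O)[C@H]1[C@]2(C)CO[Si](C)(C)C(C)(C)C | intermediate
23 | ynone: C7 ketone with C8≡C9–H | C#CC(=O)C(C)(C)[C@H]1[C@@H]2C(C)=CC(=O)[C@H]1[C@]2(C)CO[Si](C)(C)C(C)(C)C | intermediate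
24 | (1R)-1-(4-methoxyphenyl)ethan-1-ol | C[C@@H](O)c1ccc(OC)cc1 | starting material
25 | (E)-β-[(1R)-1-(4-methoxyphenyl)ethoxy]vinyl ketone, C10 CH2OTBS | C[C@@H](O/C=C/C(=O)C(C)(C)[C@H]1[C@@H]2C(C)=CC(=O)[C@H]1[C@]2(C)CO[Si](C)(C)C(C)(C)C)c1ccc(OC)cc1 | intermediate
26 | C10 hydroxymethyl compound | C[C@@H](O/C=C/C(=O)C(C)(C)[C@H]1[C@@H]2C(C)=CC(=O)[C@H]1[C@]2(C)CO)c1ccc(OC)cc1 | intermediate
27 | C10 aldehyde (not isolated) | C[C@@H](O/C=C/C(=O)C(C)(C)[C@H]1[C@@H]2C(C)=CC(=O)[C@H]1[C@]2(C)C=O)c1ccc(OC)cc1 | intermediate
28 | C10 carboxylic acid | C[C@@H](O/C=C/C(=O)C(C)(C)[C@H]1[C@@H]2C(C)=CC(=O)[C@H]1[C@]2(C)C(=O)O)c1ccc(OC)cc1 | intermediate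
29 | N-hydroxyphthalimide | O=C1c2ccccc2C(=O)N1O | starting material
30 | N-phthalimidoyl ester of 28 (radical precursor) | C[C@@H](O/C=C/C(=O)C(C)(C)[C@H]1[C@@H]2C(C)=CC(=O)[C@H]1[C@]2(C)C(=O)ON1C(=O)c2ccccc2C1=O)c1ccc(OC)cc1 | intermediate
31 | (9R)-9-[(1R)-1-(4-methoxyphenyl)ethoxy]longipin-2-ene-1,7-dione | COc1ccc([C@@H](C)O[C@@H]2CC(=O)C(C)(C)[C@@H]3[C@H]4C(=O)C=C(C)[C@@H]3[C@]42C)cc1 | intermediate
32 | (9R)-9-hydroxylongipin-2-ene-1,7-dione | O[C@@H]1CC(=O)C(C)(C)[C@@H]2[C@H]3C(=O)C=C(C)[C@@H]2[C@]31C | intermediate
33 | (2E)-2-methylbut-2-enal | C/C=C(\C)C=O | starting material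
34 | (7R,9R)-7-hydroxy-9-[(2E)-2-methylbut-2-enoyloxy]longipin-2-en-1-one | C/C=C(\C)C(=O)O[C@@H]1C[C@@H](O)C(C)(C)[C@@H]2[C@H]3C(=O)C=C(C)[C@@H]2[C@]31C | intermediate
35 | 3-methylbut-2-enoyl chloride | CC(C)=CC(Cl)=O | starting material
36 | (7R,9R)-7-(3-methylbut-2-enoyloxy)-9-[(2E)-2-methylbut-2-enoyloxy]longipin-2-en-1-one | C/C=C(\C)C(=O)O[C@@H]1C[C@@H](OC(=O)C=C(C)C)C(C)(C)[C@@H]2[C@H]3C(=O)C=C(C)[C@@H]2[C@]31C | target

**Step count and risks**
Total: 24 steps. Longest linear sequence: 23 steps (1–3, then 5–24); step 4 is a one-step side branch.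

Step 21. What may go wrong: the two transition states in which the chain swings beneath C11 or beneath C4 are told apart only by the benzylic ether, so facial discrimination at C9 may be poor; loss of the alkoxy group by β-elimination may accompany it. The fallback sets C9 after ring closure under catalyst control. It sets out from 31 as obtained, together with its C9 epimer, (9S)-9-[(1R)-1-(4-methoxyphenyl)ethoxy]longipin-2-ene-1,7-dione F1. DBU in CH2Cl2 should eliminate the benzylic alcohol from both to give one compound, longipina-2,8-diene-1,7-dione F2. Copper-catalysed enantioselective β-borylation (B2pin2, CuCl, NaOt-Bu, a chiral ferrocenyl bisphosphine, MeOH, THF) should then add boron to C9 of the less substituted enone to give 9-(pinacolatoboryl)longipin-2-ene-1,7-dione F3, boron taking the place of the C9 oxygen. Oxidation with NaBO3 returns to the route at 32.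

Step 9. What may go wrong: the α-branched phosphonate anion may add too slowly to the C5 carbonyl, which is screened by the C1 silyl ether on one face and the C10 CH2OTBS group on the other. The fallback separates addition from elimination. From 13, the lithium enolate of ethyl propanoate (LiN(i-Pr)2, THF, −78 °C) should add to give the tertiary β-hydroxy ester, ethyl 2-(6-hydroxybicycloheptan-6-yl)propanoate F4. Dehydration with bis[α,α-bis(trifluoromethyl)benzyloxy]diphenylsulfurane, which can only place the double bond exocyclic toward C6, returns to the route at 15.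

Step 23. What may go wrong: the conjugated aldehyde may form the hemiacetal and transfer hydride too slowly, so that retro-aldol opening or dehydration of 32 takes over. The fallback uses a sacrificial aldehyde and installs the tiglate by ordinary acylation. From 32, the Evans–Tishchenko reaction with acetaldehyde (SmI2 cat., THF, −10 °C) should give (7R,9R)-9-acetoxy-7-hydroxylongipin-2-en-1-one F5. Acylation with 35 (pyridine, DMAP) gives (7R,9R)-9-acetoxy-7-(3-methylbut-2-enoyloxy)longipin-2-en-1-one F6. Selective methanolysis of the acetate (K2CO3, MeOH, 0 °C), which is far more reactive than the β,β-disubstituted unsaturated ester, gives (7R,9R)-9-hydroxy-7-(3-methylbut-2-enoyloxy)longipin-2-en-1-one F7. (2E)-2-Methylbut-2-enoyl chloride with pyridine and DMAP then returns to the route at 36.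

**Further compounds**
F1 | step 21 | (9S)-9-[(1R)-1-(4-methoxyphenyl)ethoxy]longipin-2-ene-1,7-dione | COc1ccc([C@@H](C)O[C@H]2CC(=O)C(C)(C)[C@@H]3[C@H]4C(=O)C=C(C)[C@@H]3[C@]42C)cc1
F2 | step 21 | longipina-2,8-diene-1,7-dione | C1=CC(=O)C(C)(C)[C@@H]2[C@H]3C(=O)C=C(C)[C@@H]2[C@]31C
F3 | step 21 | 9-(pinacolatoboryl)longipin-2-ene-1,7-dione (boron in the position of the C9 oxygen of 32) | CC1(C)OB(OC1(C)C)[C@@H]1CC(=O)C(C)(C)[C@@H]2[C@H]3C(=O)C=C(C)[C@@H]2[C@]31C
F4 | step 9 | ethyl 2-(6-hydroxybicycloheptan-6-yl)propanoate, the aldol adduct of 13 (C5 and C6 epimers) | CCOC(=O)C(C)C1(O)[C@@H]2C(=C)C[C@H](O[Si](CC)(CC)CC)[C@H]1[C@]2(C)CO[Si](C)(C)C(C)(C)C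
F5 | step 23 | (7R,9R)-9-acetoxy-7-hydroxylongipin-2-en-1-one | CC(=O)O[C@@H]1C[C@@H](O)C(C)(C)[C@@H]2[C@H]3C(=O)C=C(C)[C@@H]2[C@]31C
F6 | step 23 | (7R,9R)-9-acetoxy-7-(3-methylbut-2-enoyloxy)longipin-2-en-1-one | CC(=O)O[C@@H]1C[C@@H](OC(=O)C=C(C)C)C(C)(C)[C@@H]2[C@H]3C(=O)C=C(C)[C@@H]2[C@]31C
F7 | step 23 | (7R,9R)-9-hydroxy-7-(3-methylbut-2-enoyloxy)longipin-2-en-1-one | O[C@@H]1C[C@@H](OC(=O)C=C(C)C)C(C)(C)[C@@H]2[C@H]3C(=O)C=C(C)[C@@H]2[C@]31C
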